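(The data stem from a simulated flask with made-up constants.)

I began with the easy step: every X charged must stand somewhere in a closed flask, so I asked where.

all flasks: X 1.5 M; Z 2.25 M
- north-west: E 0.15 M; temperature 25 °C; the very flask that is asked about, followed so far
- west: E 0.075 M; temperature 20 °C; run made earlier
- flask: E 0.150 M; temperature 25 °C; time 6.0 h

| run | time / min | D / % | X / % |
|---|---|---|---|
| north-west | 30.0 | 15.6 | 0.6 |
| north-west | 50.0 | 14.1 | 0.7 |
| north-west | 90.0 | 13.2 | 0 |
| north-west | 180 | 12.8 | 0.4 |
| north-west | 360 | 13.2 | 0 |
| west | 1.00 | 0.2 | 94.4 |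
| west | 2.00 | 12.6 | 82.1 |
| west | 4.00 | 77.8 | 8.4 |
| west | 8.00 | 63.1 | 0 |
| west | 15.0 | 39.4 | 0 |

(scatter of a reading: 1 percentage point)

- gamma: change nothing and wait 6.0 h more
- beta: at 6.0 h raise the temperature by 10 K, then wait 6.0 h
- zeta: at 6.0 h take out 90% of the D then present, then wait 6.0 h

- what is taken out of D is counted as made

* D, in percent of the X first charged, at 6.0 h
* what to do for the largest gain in D; "none" if nothing gains more than 2 percentage points (gamma / beta / zeta / none)
* D present, with what was taken out counted in, in percent of the X first charged, after beta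
* D present, with what was taken out counted in, in percent of the X first charged, after zeta

In the west run X had lost 5.60% of its charge by 1.00 min while D read 0.2%. That is close to the 5.00% which E's charge makes of X's, so I took E to remove X mole for mole. In the north-west flask this leaves a pool of 90.0% of the X charged, and X read 0% at 360 min.

D in that flask stayed flat from 90.0 min on, whereas the west run, at another temperature and another charge of E, was still falling at its last reading, 15.0 min. I read this as a balance between D and some other form, that is, thermodynamic control. So I carried the resting share s, D at rest divided by the pool at 25 °C, read as 14.5%.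

For that flask this gave me D of 13.1% at 6.0 h, and no gain from waiting. Under zeta, 90% of that D leaves the flask, s applies to the smaller pool, and the total comes to 23.1%. Beta had to lift s past 25.7% to beat that. The runs gave no reading of s at the higher temperature, so I stayed with zeta.

The forecast gave 13.1% now, 14% after beta, 23.3% after zeta and chose zeta, holding that “Heating shifts the equilibrium only modestly”.

The flask gave 13.8% now, 28.6% after beta and 24.4% after zeta, so beta gained more than the other options, 15 percentage points against 11 points for zeta.

    D ⇌ Q (K = 5.50, k = 0.150 min⁻¹, Ea = 94.0 kJ mol⁻¹, ΔH = −72.0 kJ mol⁻¹)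
    X + Z → D (k = 6.05 × 10⁻⁵ L mol⁻¹ min⁻¹, Ea = 75.0 kJ mol⁻¹)
    X + E → J (k = 4.12 L mol⁻¹ min⁻¹, Ea = 59.0 kJ mol⁻¹)
    Z ⇌ L (K = 2.00, k = 0.121 min⁻¹, Ea = 91.0 kJ mol⁻¹, ΔH = −19.0 kJ mol⁻¹)
    X + Z + D → 2 D (k = 2.09 L² mol⁻² min⁻¹, Ea = 44.0 kJ mol⁻¹)
    (constants at 25 °C)

The asked flask had come to rest: at 3600 min D stood at 13.8%, the same as at 6.0 h, and the relaxation half-life of D and Q by their own step alone, 3.91 min, is far shorter than 6.0 h. Waiting gains 0 points. Applied to the computed D, s gives 23.7% after zeta, against 24.4%. Beta changes s itself: 28.6% over the pool is 31.8%, about twice my s and higher than the 25.7% it had to pass.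

In the neighbour flask with 0.38 M of X, E's charge leaves a pool of 60.5%, so s gives D of 8.77%. The computed value for that flask is 9.31%.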